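**Retrosynthetic overview**
1. The seven-membered ring is closed last by ring-closing metathesis (C7=C8) of a cyclopentane carrying a 1-(aroyloxy)allyl arm on C5 and a 3-methylbut-3-enyl arm on C1.
2. The key bond is C6–O: the p-anisate is installed by a redox-neutral rhodium-catalysed coupling of 4-methoxybenzoic acid with a propargyl side chain (terminal alkyne to branched allylic ester), which also sets C6.
3. The C4 carbinol comes from isopropyl addition to a 2-propargyl-3,3-disubstituted cyclopentanone.
4. C1 (quaternary) and C5 come from a one-pot copper-catalysed asymmetric conjugate methylation/enolate propargylation of 3-(3-methylbut-3-enyl)cyclopent-2-enone, made from 3-ethoxycyclopent-2-enone and a homoallylic Grignard reagent.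
5. Ring order: the five-membered ring is bought as the cyclopentenone; the seven-membered ring is formed in the final step.

Atom labels C1–C10 are daucane positions of the target: C1 is the methyl-bearing ring-fusion carbon, C4 the isopropyl carbinol, C5 the ring-fusion CH, C6 the ester-bearing carbon, and C7=C8 the ring alkene with the methyl on C8.

Assumption: the sense of induction of the two chiral ligands (phosphoramidite in step 2, DIOP in step 4) is taken by analogy with simpler substrates; if a first run shows the opposite sense, the antipodal ligand is used with no other change.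

**Step 1**
Reactants: 1 3-ethoxycyclopent-2-en-1-one; 2 4-bromo-2-methylbut-1-ene
Product: 5 3-(3-methylbut-3-en-1-yl)cyclopent-2-en-1-one, via Grignard reagent 3 (not isolated), via magnesium alkoxide adduct 4 (not isolated)
Conditions: 2, Mg, THF, rt; then 1, 0 °C to rt; then 1 M aq HCl, 0 °C
Reagents that add atoms: water, O
Why: Stork–Danheiser-type sequence in which 1,2-addition of the Grignard reagent to the vinylogous ester and acid hydrolysis of the enol ether carbinol (loss of ethanol and water) transpose the carbonyl to give the 3-substituted enone; no stereocentre is formed.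

**Step 2**
Reactants: 5 3-(3-methylbut-3-en-1-yl)cyclopent-2-en-1-one
Product: 8 (2R,3S)-3-methyl-3-(3-methylbut-3-en-1-yl)-2-(prop-2-yn-1-yl)cyclopentan-1-one, via dimethylaluminium enolate 6 (not isolated), via lithium aluminate enolate 7 (not isolated)
Conditions: Me3Al (1.5 equiv), CuTC (copper thiophene-2-carboxylate, CuO2CC4H3S, 5 mol %), chiral biphenol-derived phosphoramidite (10 mol %), Et2O, −30 °C; then THF, MeLi (1.6 equiv), −30 °C; then DMPU, propargyl bromide (3 equiv), −30 °C to rt
Reagents that add atoms: trimethylaluminium, C[Al](C)C; propargyl bromide, C#CCBr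
Why: Copper-catalysed asymmetric conjugate addition of Me3Al (ligand-controlled methyl delivery to one enone face sets the C1 quaternary centre, 3S) gives a regiodefined enolate that, activated as the aluminate, undergoes SN2 alkylation at C5 anti to the larger butenyl arm, so the propargyl group ends up trans to that arm and cis to the methyl (2R).

**Step 3**
Reactants: 8 (2R,3S)-3-methyl-3-(3-methylbut-3-en-1-yl)-2-(prop-2-yn-1-yl)cyclopentan-1-one
Product: 9 (1R,2R,3S)-3-methyl-3-(3-methylbut-3-en-1-yl)-1-(propan-2-yl)-2-(prop-2-yn-1-yl)cyclopentan-1-ol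
Conditions: iPrMgCl (3 equiv), CeCl3 (3 equiv), THF, −78 to −40 °C; aq NH4Cl
Reagents that add atoms: isopropylmagnesium chloride, CC(C)[Mg]Cl
Why: Organocerium 1,2-addition (weakly basic, so enolisation and reduction are suppressed and the excess covers the alkyne C–H) occurs on the carbonyl face opposite the adjacent propargyl group, placing the new C4 hydroxyl cis to the propargyl arm and to the C1 methyl (1R).

**Step 4**
Reactants: 9 (1R,2R,3S)-3-methyl-3-(3-methylbut-3-en-1-yl)-1-(propan-2-yl)-2-(prop-2-yn-1-yl)cyclopentan-1-ol; 10 4-methoxybenzoic acid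
Product: 12 (1S)-1-[(1S,2R,5S)-2-hydroxy-5-methyl-5-(3-methylbut-3-en-1-yl)-2-(propan-2-yl)cyclopentyl]prop-2-en-1-yl 4-methoxybenzoate, via allene 11 (not isolated)
Conditions: [Rh(cod)Cl]2 (2.5 mol %), (S,S)-DIOP (6 mol %), 10 (1.5 equiv), ClCH2CH2Cl, 70 °C, 16 h
Reagents that add atoms: none
Why: Proposed new method: a reagent-controlled, hydroxyl-tolerant redox-neutral coupling of a terminal alkyne with a carboxylic acid at a neopentylic ring position, in which monovalent rhodium and 10 give a trivalent rhodium hydride carboxylate that isomerises the alkyne to allene 11, adds again to its central carbon to form a σ/π-allyl rhodium carboxylate, and closes the C6–O bond by inner-sphere reductive elimination at the substituted allyl terminus, the C2-symmetric DIOP pocket selecting the C6 face (6S) over the bias of the resident C5 centre while the free C4 hydroxyl and the 1,1-disubstituted alkene are left alone; the closest known reaction type is the rhodium/DIOP-catalysed addition of carboxylic acids to simple terminal alkynes and allenes giving branched allylic esters, which has not been shown for a propargylic CH2 on a stereogenic ring carbon flanked by two fully substituted carbons and bearing a free β-tertiary alcohol.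

**Step 5**
Reactants: 12 (1S)-1-[(1S,2R,5S)-2-hydroxy-5-methyl-5-(3-methylbut-3-en-1-yl)-2-(propan-2-yl)cyclopentyl]prop-2-en-1-yl 4-methoxybenzoate
Product: 13 (3R,3aS,4S,8aS)-3-hydroxy-6,8a-dimethyl-3-(propan-2-yl)-1,2,3,3a,4,7,8,8a-octahydroazulen-4-yl 4-methoxybenzoate
Conditions: second-generation Grubbs catalyst RuCl2(=CHPh)(PCy3)(H2IMes) (5–10 mol %), toluene (5 mM), 80 °C
Reagents that add atoms: none
Why: Ring-closing metathesis of the vinyl group onto the 1,1-disubstituted alkene closes the trans-fused seven-membered ring and forms the trisubstituted C7=C8 alkene with loss of ethene, the tertiary alcohol and the ester being inert to the ruthenium carbene and no stereocentre being touched.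

**Compound list**
1 | 3-ethoxycyclopent-2-en-1-one | CCOC1=CC(=O)CC1 | starting material
2 | 4-bromo-2-methylbut-1-ene | CC(=C)CCBr | starting material
3 | (3-methylbut-3-en-1-yl)magnesium bromide | CC(=C)CC[Mg]Br | intermediate
4 | bromomagnesium 3-ethoxy-1-(3-methylbut-3-en-1-yl)cyclopent-2-en-1-olate (racemic) | CCOC1=CC(CCC(C)=C)(O[Mg]Br)CC1 | intermediate
5 | 3-(3-methylbut-3-en-1-yl)cyclopent-2-en-1-one | CC(=C)CCC1=CC(=O)CC1 | intermediate
6 | dimethylaluminium (3S)-3-methyl-3-(3-methylbut-3-en-1-yl)cyclopent-1-en-1-olate | C[Al](C)OC1=C[C@@](C)(CCC(C)=C)CC1 | intermediate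
7 | lithium trimethyl{[(3S)-3-methyl-3-(3-methylbut-3-en-1-yl)cyclopent-1-en-1-yl]oxy}aluminate | [Li+].C[Al-](C)(C)OC1=C[C@@](C)(CCC(C)=C)CC1 | intermediate
8 | (2R,3S)-3-methyl-3-(3-methylbut-3-en-1-yl)-2-(prop-2-yn-1-yl)cyclopentan-1-one | C#CC[C@@H]1[C@@](C)(CCC(C)=C)CCC1=O | intermediate
9 | (1R,2R,3S)-3-methyl-3-(3-methylbut-3-en-1-yl)-1-(propan-2-yl)-2-(prop-2-yn-1-yl)cyclopentan-1-ol | C#CC[C@@H]1[C@@](C)(CCC(C)=C)CC[C@@]1(O)C(C)C | intermediate
10 | 4-methoxybenzoic acid | COc1ccc(cc1)C(O)=O | starting material
11 | (1R,2R,3S)-3-methyl-3-(3-methylbut-3-en-1-yl)-1-(propan-2-yl)-2-(propa-1,2-dien-1-yl)cyclopentan-1-ol | C=C=C[C@@H]1[C@@](C)(CCC(C)=C)CC[C@@]1(O)C(C)C | intermediate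
12 | (1S)-1-[(1S,2R,5S)-2-hydroxy-5-methyl-5-(3-methylbut-3-en-1-yl)-2-(propan-2-yl)cyclopentyl]prop-2-en-1-yl 4-methoxybenzoate | COc1ccc(cc1)C(=O)O[C@@H](C=C)[C@@H]2[C@@](C)(CCC(C)=C)CC[C@@]2(O)C(C)C | intermediate
13 | (3R,3aS,4S,8aS)-3-hydroxy-6,8a-dimethyl-3-(propan-2-yl)-1,2,3,3a,4,7,8,8a-octahydroazulen-4-yl 4-methoxybenzoate (trans-fused; C4 hydroxyl cis to the C1 methyl; ester oxygen on the face of H-5) | COc1ccc(C(=O)O[C@H]2C=C(C)CC[C@@]3(C)CC[C@@](O)(C(C)C)[C@H]23)cc1 | target

**Total step count:** 5
**Longest linear sequence:** 5 steps (from 1 or 2)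

**Steps most likely to fail**

Step 4, the proposed new coupling. The crowded allyl terminus may give the linear ester or a diene by β-hydride elimination, the ligand and the resident C5 centre may be mismatched, or the C4 hydroxyl may cyclise onto the allene. The fallback uses known chemistry only, sets out from enone 5 and comes back at 12. The conjugate addition of step 2 is run unchanged to enolate 6, which is treated with acrolein at −78 °C instead of being propargylated. The closed Zimmerman–Traxler aldol of this cyclic enolate adds anti to the butenyl arm and anti at the carbinol to give (2S,3S)-2-[(1S)-1-hydroxyprop-2-en-1-yl]-3-methyl-3-(3-methylbut-3-en-1-yl)cyclopentan-1-one F4. Addition of iPrMgCl/CeCl3 (4 equiv, THF, −78 °C) as in step 3 gives (1R,2S,3S)-2-[(1S)-1-hydroxyprop-2-en-1-yl]-3-methyl-3-(3-methylbut-3-en-1-yl)-1-(propan-2-yl)cyclopentan-1-ol F5. 4-Methoxybenzoyl chloride, DMAP and pyridine at 0 °C acylate only the secondary allylic hydroxyl and deliver 12.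

Step 2, the one-pot conjugate addition/propargylation. The hindered aluminate 7 may alkylate slowly, at the other α-carbon after proton exchange, or with weak facial control; residual minor enantiomer is less of a concern because step 4 turns it into a separable diastereomer. The fallback sets out from enone 5 and comes back at 8, replacing the basic enolate alkylation by a cationic propargylation of a neutral enol ether. Enolate 6 is trapped in the conjugate-addition flask with Et3SiOTf to give triethyl{[(3S)-3-methyl-3-(3-methylbut-3-en-1-yl)cyclopent-1-en-1-yl]oxy}silane F1, which is isolated. Methyl propargyl ether and Co2(CO)8 give hexacarbonyl(μ-3-methoxyprop-1-yne)dicobalt F2. A Nicholas reaction of F1 with F2 (BF3·OEt2, CH2Cl2, −78 °C) attacks regiospecifically at C5 and anti to the butenyl arm, giving the hexacarbonyldicobalt complex of ketone 8 F3. (NH4)2Ce(NO3)6 in acetone at 0 °C removes the cobalt and returns 8.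

Step 5, the ring-closing metathesis. The vinyl group sits next to a bulky aroyloxy group and a crowded ring carbon, the partner alkene is 1,1-disubstituted, and the ring is trans-fused, so initiation may be slow and oligomers may form. The fallback sets out from 12 and comes back at 13, closing the ring on the free allylic alcohol and acylating last. K2CO3 in MeOH removes the anisate and gives the diol F5 already described. Its free allylic hydroxyl speeds carbene formation, and the same ruthenium catalyst closes the ring to (3R,3aS,4S,8aS)-6,8a-dimethyl-3-(propan-2-yl)-1,2,3,3a,4,7,8,8a-octahydroazulene-3,4-diol F6. 4-Methoxybenzoyl chloride, DMAP and pyridine at 0 °C acylate the secondary allylic hydroxyl selectively to give 13.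

**Further compounds**
F1 | step 2 | triethyl{[(3S)-3-methyl-3-(3-methylbut-3-en-1-yl)cyclopent-1-en-1-yl]oxy}silane | CC[Si](CC)(CC)OC1=C[C@@](C)(CCC(C)=C)CC1
F2 | step 2 | hexacarbonyl(μ-3-methoxyprop-1-yne)dicobalt | COC[C]12[Co]3(=C=O)(=C=O)(=C=O)[Co]1(=C=O)(=C=O)(=C=O)[CH]23
F3 | step 2 | hexacarbonyldicobalt complex of (2R,3S)-3-methyl-3-(3-methylbut-3-en-1-yl)-2-(prop-2-yn-1-yl)cyclopentan-1-one | O=C1CC[C@](C)(CCC(C)=C)[C@H]1C[C]23[Co]4(=C=O)(=C=O)(=C=O)[Co]2(=C=O)(=C=O)(=C=O)[CH]34
F4 | step 4 | (2S,3S)-2-[(1S)-1-hydroxyprop-2-en-1-yl]-3-methyl-3-(3-methylbut-3-en-1-yl)cyclopentan-1-one | C=C[C@H](O)[C@@H]1[C@@](C)(CCC(C)=C)CCC1=O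
F5 | step 4 | (1R,2S,3S)-2-[(1S)-1-hydroxyprop-2-en-1-yl]-3-methyl-3-(3-methylbut-3-en-1-yl)-1-(propan-2-yl)cyclopentan-1-ol | C=C[C@H](O)[C@@H]1[C@@](C)(CCC(C)=C)CC[C@@]1(O)C(C)C
F6 | step 5 | (3R,3aS,4S,8aS)-6,8a-dimethyl-3-(propan-2-yl)-1,2,3,3a,4,7,8,8a-octahydroazulene-3,4-diol | O[C@H]1C=C(C)CC[C@@]2(C)CC[C@@](O)(C(C)C)[C@H]12
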